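The cyclohexanone ring C1–C9–C5–C6–C7–C8 is opened at C1–C8, which exposes a hidden symmetry: the ring segment C6–C7(prenyl)–C8Me2 and the C5 side chain are two copies of one lavandulyl unit. The precursor is therefore a C2-symmetric 2,2-bis-lavandulyl cyclohexane-1,3,5-trione. A temporary iodoether ring ties one chain to an enol oxygen, which fixes C5, masks that isopropenyl group and leaves the other chain free. In the key step acid turns the free isopropenyl group into the C8 cation, and C1 of the enol captures it, as in the biosynthesis, closing the bicyclo[3.3.1]nonane with C7-endo prenyl. Zinc later reopens the iodoether.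

Key step: step 11

Remark on numbering: C1 = bridgehead with the 3-hydroxy-3-methylbutyl chain, C2 (C=O), C3 (aroyl), C4 (enol), C5 = bridgehead with the lavandulyl chain, C6 (CH2), C7 (prenyl), C8 (CMe2), C9 (bridging C=O); O4 and O9 are the oxygens on C4 and C9. Lavandulyl = 5-methyl-2-(prop-1-en-2-yl)hex-4-en-1-yl.

Remark on descriptors: the lavandulyl stereocentre keeps one spatial arrangement throughout; its CIP descriptor is S in 4–6 and R from 8 on and in the target only because the priorities of its neighbours change.

Assumption: (S)-lavandulol is not taken as a purchasable compound and is made in steps 1–3.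

Step 1
Reactants: 1 (4S)-4-benzyl-1,3-oxazolidin-2-one; 2 3-methylbut-2-enoyl chloride
Product: 3 (4S)-4-benzyl-3-(3-methylbut-2-enoyl)-1,3-oxazolidin-2-one
Conditions: n-BuLi, THF, −78 °C; then 2, −78 → 0 °C
Reagents that add atoms: none
Why: N-acylation of the lithiated oxazolidinone (Evans imide formation); no stereocentre is formed.

Step 2
Reactants: 3
Product: 4 (4S)-4-benzyl-3-[(2S)-5-methyl-2-(prop-1-en-2-yl)hex-4-enoyl]-1,3-oxazolidin-2-one
Conditions: NaN(SiMe3)2, THF, −78 °C; prenyl bromide, −78 → −40 °C
Reagents that add atoms: prenyl bromide (1-bromo-3-methylbut-2-ene), CC(C)=CCBr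
Why: γ-deprotonation should give the chelated Z-dienolate, which is alkylated at the α-carbon on the face away from the benzyl group (Evans asymmetric alkylation in its deconjugative form), setting the lavandulyl stereocentre that becomes both C7 and the side-chain centre.

Step 3
Reactants: 4
Product: 5 (S)-lavandulol
Conditions: LiBH4, MeOH (1 equiv), Et2O, 0 °C
Reagents that add atoms: none
Why: reductive cleavage of the imide to the primary alcohol under conditions mild enough to leave the α-centre and the β,γ-alkene in place; the auxiliary is recovered.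

Step 4
Reactants: 5
Product: 6 (S)-lavandulyl iodide
Conditions: I2, PPh3, imidazole, CH2Cl2, 0 °C
Reagents that add atoms: iodine, [I][I]
Why: Appel-type iodination of the primary alcohol; the stereocentre is not involved.

Step 5
Reactants: 7 methyl acetoacetate; 6 (S)-lavandulyl iodide
Product: 8 methyl 2-[(2R)-lavandulyl]-3-oxobutanoate (both epimers at C2)
Conditions: 7 (1.6 equiv), NaH (1.5 equiv), DMF, 0 °C; then 6 (1.0 equiv), 50 °C
Reagents that add atoms: none
Why: SN2 C-alkylation of the sodium enolate of the β-keto ester (acetoacetic ester alkylation), with 7 in excess to hold the reaction at the mono-alkyl stage; the lavandulyl centre is untouched and the new enolisable α-centre is left uncontrolled because it stops being a stereocentre in step 6.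

Step 6
Reactants: 8 methyl 2-[(2R)-lavandulyl]-3-oxobutanoate; 6 (S)-lavandulyl iodide
Product: 9 methyl 2,2-bis[(2R)-lavandulyl]-3-oxobutanoate
Conditions: NaH (1.2 equiv), DMF, 0 °C; then 6 (1.3 equiv), 70 °C
Reagents that add atoms: none
Why: second SN2 C-alkylation of the β-keto ester enolate (acetoacetic ester alkylation) with a further equivalent of the iodide; the new quaternary carbon carries two identical chains and is not a stereocentre, so both epimers of 8 converge on one compound.

Step 7
Reactants: 9
Product: 10 methyl 2,2-bis[(2R)-lavandulyl]-3,5-dioxohexanoate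
Conditions: MgBr2·OEt2 (2.5 equiv), iPr2NEt (3 equiv), 1-acetylbenzotriazole (1.5 equiv), CH2Cl2, 25 °C; aq HCl (1 M) work-up
Reagents that add atoms: 1-acetylbenzotriazole, CC(=O)n1nnc2ccccc21
Why: soft enolisation, in which magnesium coordination makes the methyl ketone (the only enolisable position) acidic enough for the amine base and the magnesium enolate is C-acylated by the acylbenzotriazole (crossed Claisen-type acylation to the 1,3-diketone); the excess base takes up the more acidic product, so conversion is not capped, and no stereocentre is formed.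

Step 8
Reactants: 10
Product: 11 2,2-bis[(2R)-lavandulyl]cyclohexane-1,3,5-trione
Conditions: LiN(iPr)2 (2.5 equiv), THF, −78 → 0 °C; aq NH4Cl
Reagents that add atoms: none
Why: the 1,3-diketone dianion, formed at the central CH2 and then at the terminal CH3, attacks the neighbouring ester through its terminal carbon (Claisen condensation in its Dieckmann-type ring-closing form, 6-exo-trig) to give the C2-symmetric trione without a new stereocentre, and the non-nucleophilic amide base at low temperature limits retro-Claisen cleavage at the fully substituted β-keto ester.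

Step 9
Reactants: 11
Product: 12 mono-iodoether (2-iodomethyl-2-methyl-3-prenyl-4a-lavandulyl-tetrahydrochromene-5,7-dione)
Conditions: NaH (1.0 equiv), THF, 0 °C; I2 (1.0 equiv), −40 → −20 °C, dark
Reagents that add atoms: iodine, [I][I]
Why: iodoetherification (6-exo iodocyclisation) of the mono-enolate, in which an enol oxygen next to the quaternary carbon opens the iodonium ion of one isopropenyl group; the ring fusion forces the second lavandulyl chain axial on the forming pyran, so only the pairing that keeps the ring prenyl equatorial avoids a 1,3-diaxial clash, the C2 axis makes this pairing identical for either chain, and one diastereomer should therefore form with C5 as a defined stereocentre, while the limiting iodine and the single equivalent of base keep the less acidic product from cyclising again and the CH2I-bearing carbon (CH2I expected equatorial) is erased in step 17.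

Step 10
Reactants: 12
Product: 13 C1-(2-methoxycarbonylethyl) derivative of 12
Conditions: methyl acrylate (1.1 equiv), DBU (0.2 equiv), MeCN, 0 → 25 °C
Reagents that add atoms: methyl acrylate, C=CC(=O)OC
Why: Michael addition of the only active methylene (C1, between C2=O and C9=O) installs three carbons of the later hydroxy-isopentyl chain; the mono-adduct is more hindered than 12, which should hold the reaction at one addition, and C1 stays enolised, so no stereocentre is fixed here.

Step 11
Reactants: 13
Product: 15 tricyclic iodoether diketo ester, via C8 tertiary carbocation 14 (not isolated)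
Conditions: HCO2H–CH2Cl2 (1:1), 0 → 25 °C; then aq NaHCO3
Reagents that add atoms: none
Why: Markovnikov protonation of the isopropenyl group of the free lavandulyl chain gives tertiary cation 14 at C8, which is captured by C1 of the enolised 1,3-diketone to join two fully substituted carbons; the closest known reaction type is the formic acid-mediated cation–enol cyclisation of dearomatised prenylated acylphloroglucinols. The six-membered ring C1–C9–C5–C6–C7–C8 closes with the enol double bond C9=C1 inside the new ring (6-enolendo mode) through a boat-like transition state that keeps the C7 prenyl group pseudo-equatorial. The only new stereocentre, C1, is fixed by the C5–C6–C7–C8 tether, which can reach C1 only from the face of C5 that carries C6; C5 and C7 are already set, so the prenyl group can only end endo. The step needs C-attack at C1 to win over attack at O9, attack at C3 and proton loss: O-alkylation at O9 gives a tertiary alkyl enol ether that re-ionises in the acid, attack at C3 gives an oxocarbenium ion that could lose its proton only to a bridgehead alkene and therefore reverts, and proton loss only returns the alkene, so the C-alkylated diketone is the one irreversible exit. Protonation of a prenyl group is also reversible, and its one forward path, six-ring closure onto the free isopropenyl CH2, should be outrun because the isopropenyl group is protonated with the enol poised as internal nucleophile, whereas a prenyl cation has to form without such assistance. The iodoether, the methyl ester and the vinylogous ester should survive the acid.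

Step 12
Reactants: 15
Product: 17 trimethylsilyl ether of the tertiary alcohol, via tertiary alcohol 16 (not isolated)
Conditions: MeMgBr (3 equiv), THF, −40 → 0 °C; aq NH4Cl; then 1-(trimethylsilyl)imidazole, CH2Cl2, 25 °C
Reagents that add atoms: methylmagnesium bromide, C[Mg]Br; 1-(trimethylsilyl)imidazole, C[Si](C)(C)n1ccnc1
Why: double Grignard addition to the unhindered ester builds the 3-hydroxy-3-methylbutyl chain while the bridging C9 ketone (between two quaternary carbons) and the C2 vinylogous ester carbonyl (next to quaternary C1) should be too hindered to compete, and silylation then removes the only acidic OH before step 15.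

Step 13
Reactants: 18 3,4-dihydroxybenzoic acid
Product: 19 tert-butyldimethylsilyl 3,4-bis(tert-butyldimethylsilyloxy)benzoate
Conditions: TBSCl (3.3 equiv), imidazole, DMF, 25 °C
Reagents that add atoms: tert-butyldimethylsilyl chloride, CC(C)(C)[Si](C)(C)Cl
Why: exhaustive silylation of both phenols and the acid (silyl ether and silyl ester formation).

Step 14
Reactants: 19
Product: 20 3,4-bis(tert-butyldimethylsilyloxy)benzoyl chloride
Conditions: (COCl)2, DMF (cat.), CH2Cl2, 0 → 25 °C
Reagents that add atoms: oxalyl chloride, O=C(Cl)C(Cl)=O
Why: direct conversion of the silyl ester into the acid chloride by the Vilsmeier-type chloroiminium reagent under neutral conditions; the aryl silyl ethers are untouched.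

Step 15
Reactants: 17; 20
Product: 21 C3-aroylated tricycle
Conditions: LiTMP (lithium 2,2,6,6-tetramethylpiperidide, 1.2 equiv), THF, −78 °C; then 20, −78 → −40 °C
Reagents that add atoms: none
Why: deprotonation of C3–H, the vinylic α-proton of the β-alkoxy enone and the only acidic C–H left, followed by C-acylation (α-lithiation and acylation of a vinylogous ester) places the aroyl group next to the iodoether oxygen O4.

Step 16
Reactants: 21
Product: 22 desilylated iodoether
Conditions: Bu4NF (3.3 equiv), AcOH (3.3 equiv), THF, 0 °C
Reagents that add atoms: none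
Why: buffered fluoride cleavage of the two aryl silyl ethers and the tertiary silyl ether, done while the enol and the isopropenyl group are still locked in the iodoether.

Step 17
Reactants: 22
Product: 23 target
Conditions: Zn dust, NH4Cl, EtOH–THF–H2O, 40 °C
Reagents that add atoms: none
Why: reductive β-elimination of the β-iodo ether by zinc (Boord-type elimination) regenerates the isopropenyl group and the C4 enol in one operation without acid, so the enol cannot add back to the alkene.

Compound list
1 | (4S)-4-benzyl-1,3-oxazolidin-2-one | O=C1N[C@@H](Cc2ccccc2)CO1 | starting material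
2 | 3-methylbut-2-enoyl chloride | CC(C)=CC(=O)Cl | starting material
3 | (4S)-4-benzyl-3-(3-methylbut-2-enoyl)-1,3-oxazolidin-2-one | CC(C)=CC(=O)N1[C@@H](Cc2ccccc2)COC1=O | intermediate
4 | (4S)-4-benzyl-3-[(2S)-5-methyl-2-(prop-1-en-2-yl)hex-4-enoyl]-1,3-oxazolidin-2-one | C=C(C)[C@H](CC=C(C)C)C(=O)N1[C@@H](Cc2ccccc2)COC1=O | intermediate
5 | (2S)-5-methyl-2-(prop-1-en-2-yl)hex-4-en-1-ol, (S)-lavandulol | C=C(C)[C@H](CC=C(C)C)CO | intermediate
6 | (3S)-3-(iodomethyl)-2,6-dimethylhepta-1,5-diene, (S)-lavandulyl iodide | C=C(C)[C@H](CC=C(C)C)C[I] | intermediate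
7 | methyl acetoacetate (methyl 3-oxobutanoate) | CC(=O)CC(=O)OC | starting material
8 | methyl 2-[(2R)-lavandulyl]-3-oxobutanoate, both epimers at C2 | CC(=O)C(C[C@@H](CC=C(C)C)C(C)=C)C(=O)OC | intermediate
9 | methyl 2,2-bis[(2R)-lavandulyl]-3-oxobutanoate | CC(=O)C(C[C@@H](CC=C(C)C)C(C)=C)(C[C@@H](CC=C(C)C)C(C)=C)C(=O)OC | intermediate
10 | methyl 2,2-bis[(2R)-lavandulyl]-3,5-dioxohexanoate | CC(=O)CC(=O)C(C[C@@H](CC=C(C)C)C(C)=C)(C[C@@H](CC=C(C)C)C(C)=C)C(=O)OC | intermediate
11 | 2,2-bis[(2R)-lavandulyl]cyclohexane-1,3,5-trione, drawn as its dienol 3,5-dihydroxy-4,4-bis(lavandulyl)cyclohexa-2,5-dien-1-one | O=C1C=C(O)C(C[C@@H](CC=C(C)C)C(C)=C)(C[C@@H](CC=C(C)C)C(C)=C)C(O)=C1 | intermediate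
12 | 2-(iodomethyl)-2-methyl-3-(3-methylbut-2-en-1-yl)-4a-[(2R)-lavandulyl]-2,3,4,4a-tetrahydro-5H-chromene-5,7(6H)-dione; chair pyran with 3-prenyl and CH2I equatorial and the 4a chain axial (3-prenyl trans to the 4a chain); ring O = O4, C4a = C5, C5 = C9, C6 = C1, C7 = C2, C8 = C3 | C=C(C)[C@H](CC=C(C)C)C[C@@]1(C[C@@H](CC=C(C)C)[C@](C)(C[I])O2)C(=O)CC(=O)C=C12 | intermediate
13 | 12 with a CH2CH2CO2Me chain on C1 (chromene C6), drawn as the C9 enol | C=C(C)[C@H](CC=C(C)C)C[C@@]1(C[C@@H](CC=C(C)C)[C@](C)(C[I])O2)C(O)=C(CCC(=O)OC)C(=O)C=C12 | intermediate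
14 | C8 tertiary carbocation from protonation of the isopropenyl group of 13 | C[C+](C)[C@H](CC=C(C)C)C[C@@]1(C[C@@H](CC=C(C)C)[C@](C)(C[I])O2)C(O)=C(CCC(=O)OC)C(=O)C=C12 | intermediate
15 | bicyclo[3.3.1]non-3-ene-2,9-dione with CH2CH2CO2Me on C1, endo-prenyl on C7, gem-dimethyl on C8 and the iodoether pyran of 12 fused at O4/C4–C5; C1, C5, C7 and the pyran prenyl carbon configured as in the target | [I]C[C@](C)(O3)[C@H](CC=C(C)C)C[C@@]12C[C@@H](CC=C(C)C)C(C)(C)[C@@](CCC(=O)OC)(C(=O)C=C13)C2=O | intermediate
16 | 15 with the C1 chain converted into CH2CH2C(CH3)2OH | [I]C[C@](C)(O3)[C@H](CC=C(C)C)C[C@@]12C[C@@H](CC=C(C)C)C(C)(C)[C@@](CCC(C)(C)O)(C(=O)C=C13)C2=O | intermediate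
17 | trimethylsilyl ether of 16 | [I]C[C@](C)(O3)[C@H](CC=C(C)C)C[C@@]12C[C@@H](CC=C(C)C)C(C)(C)[C@@](CCC(C)(C)O[Si](C)(C)C)(C(=O)C=C13)C2=O | intermediate
18 | 3,4-dihydroxybenzoic acid | O=C(O)c1ccc(O)c(O)c1 | starting material
19 | tert-butyldimethylsilyl 3,4-bis(tert-butyldimethylsilyloxy)benzoate | CC(C)(C)[Si](C)(C)OC(=O)c1ccc(O[Si](C)(C)C(C)(C)C)c(O[Si](C)(C)C(C)(C)C)c1 | intermediate
20 | 3,4-bis(tert-butyldimethylsilyloxy)benzoyl chloride | O=C(Cl)c1ccc(O[Si](C)(C)C(C)(C)C)c(O[Si](C)(C)C(C)(C)C)c1 | intermediate
21 | 17 carrying the 3,4-bis(tert-butyldimethylsilyloxy)benzoyl group on C3 | [I]C[C@](C)(O3)[C@H](CC=C(C)C)C[C@@]12C[C@@H](CC=C(C)C)C(C)(C)[C@@](CCC(C)(C)O[Si](C)(C)C)(C(=O)C(C(=O)c4ccc(O[Si](C)(C)C(C)(C)C)c(O[Si](C)(C)C(C)(C)C)c4)=C13)C2=O | intermediate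
22 | iodoether of the target: 3-(3,4-dihydroxybenzoyl) tricycle with free tertiary alcohol and the O4–C(CH3)(CH2I) pyran | [I]C[C@](C)(O3)[C@H](CC=C(C)C)C[C@@]12C[C@@H](CC=C(C)C)C(C)(C)[C@@](CCC(C)(C)O)(C(=O)C(C(=O)c4ccc(O)c(O)c4)=C13)C2=O | intermediate
23 | CNP0148616.1 | C=C(C)[C@H](CC=C(C)C)C[C@@]12C[C@@H](CC=C(C)C)C(C)(C)[C@@](CCC(C)(C)O)(C(=O)C(C(=O)c3ccc(O)c(O)c3)=C1O)C2=O | target

Total step count: 17 steps.
Longest linear sequence: 15 steps (steps 1–12 and 15–17); steps 13 and 14 prepare 20.

Steps most likely to fail

Step 11. A prenyl group of the free chain may be protonated first and close a six-membered ring onto the still free isopropenyl group, or the C8 cation may undergo a 1,2-hydride shift or lose the C7 proton faster than it is captured at congested C1, which would erase the C7 configuration. Fallback, from 13 back to 15: the cation is made by ionisation at a fixed position. Markovnikov hydration of the 1,1-disubstituted alkene of 13 (Co(acac)2, PhSiH3, O2, iPrOH, 0 °C; the trisubstituted prenyl groups should react more slowly) should give tertiary alcohol F1, in which no isopropenyl group is left to trap a prenyl cation. Bi(OTf)3 (5 mol %) in CH2Cl2 at −40 °C should then ionise F1 at C8 and deliver 15 by dehydrative C-alkylation of the 1,3-diketone.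

Step 9. The second lavandulyl chain may cyclise as well once proton transfer regenerates an enolate, the enolate may be iodinated at carbon, and the two chair transition states may be told apart less well than expected. Fallback, from 11 back to 12: both chains are closed on purpose and one ring is reopened. NaHCO3 (2.5 equiv) and I2 (2.2 equiv) in MeCN should convert 11 into the C2-symmetric bis-iodoether F2 through the same favoured chair on both sides. Zinc dust (1 equiv) with NH4Cl in EtOH then reopens one ring; because the two rings of F2 are homotopic, either opening gives 12, and recovered F2 and 11 are recycled.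

Step 6. E2 elimination of the β-branched iodide to a conjugated diene and O-alkylation may outrun the second C-alkylation at the congested carbon. Fallback, from 6 back to 9: the quaternary carbon is built on dimethyl malonate, whose anion is alkylated at carbon only. Double alkylation of dimethyl malonate with 6 (NaH, DMSO, 60 °C) should give malonate F3, KOH (1 equiv) in MeOH–H2O the half-ester F4, and (COCl)2 the acid chloride F5; LiCuMe2 in Et2O at −78 °C should then convert F5 into the methyl ketone 9.

Further compounds
F1 | step 11 | tertiary alcohol from Markovnikov hydration of the free isopropenyl group of 13 | CC(C)(O)[C@H](CC=C(C)C)C[C@@]1(C[C@@H](CC=C(C)C)[C@](C)(C[I])O2)C(O)=C(CCC(=O)OC)C(=O)C=C12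
F2 | step 9 | C2-symmetric bis-iodoether of 11, both lavandulyl chains closed on O4 and O9 with equatorial prenyl groups | O=C1C=C2O[C@@](C)(C[I])[C@H](CC=C(C)C)C[C@@]23C[C@@H](CC=C(C)C)[C@](C)(C[I])OC3=C1
F3 | step 6 | dimethyl 2,2-bis[(2R)-lavandulyl]propanedioate | COC(=O)C(C[C@@H](CC=C(C)C)C(C)=C)(C[C@@H](CC=C(C)C)C(C)=C)C(=O)OC
F4 | step 6 | 3-methoxy-3-oxo-2,2-bis[(2R)-lavandulyl]propanoic acid | COC(=O)C(C[C@@H](CC=C(C)C)C(C)=C)(C[C@@H](CC=C(C)C)C(C)=C)C(=O)O
F5 | step 6 | methyl 3-chloro-3-oxo-2,2-bis[(2R)-lavandulyl]propanoate | COC(=O)C(C[C@@H](CC=C(C)C)C(C)=C)(C[C@@H](CC=C(C)C)C(C)=C)C(=O)Cl
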